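The readings are simulated for substances that don't exist, noise included.

If a substrate can leave only by becoming its own product, the gap between the two substrates equals the gap between the two products. This flask holds a racemic substrate with partner and a single-handed catalyst. Its first hours are followed, and I must say what stands at the asked time.

all flasks: left-handed substrate 0.80 M; right-handed substrate 0.80 M; catalyst 41 mM

|  | partner | remark | time |
|---|---|---|---|
| winter | 1.6 M | the very flask that is asked about, followed so far |  |
| flask | 1.60 M |  | 5.0 h |

winter run (percent of the left-handed substrate and right-handed substrate together charged)

| time / h | left-handed substrate / % | right-handed substrate / % |
|---|---|---|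
| 0.333 | 44.9 | 46.7 |
| 0.833 | 40.0 | 43.7 |
| 1.50 | 36.8 | 40.2 |
| 2.50 | 34.9 | 37.4 |

(readings scatter by 0.3 percentage points)

- catalyst is single-handed; left-handed substrate and right-handed substrate are mirror images of each other, charged as a racemate, each of them at the stated concentration
- an excess is the difference of the two amounts in percent of their sum
- an excess is below zero if the other one leads

- part of the left-handed substrate and right-handed substrate charged together that has reacted at 5.0 h
- excess of left-handed product over right-handed product in the product at 5.0 h
- excess of right-handed substrate over left-handed substrate among what is left of the two at 5.0 h

My first way is that ledger. Dividing the right-handed lead by the part reacted gives a product excess of 21.4% at the first reading, but 9.03% at the last. With substrates this close, a single-handed catalyst should hand out a steady excess, so a sinking figure means the ledger cheats.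

My second way supposes that the two substrates turn into each other, which is dynamic kinetic resolution. Each point reacted then adds a fixed share to the gap, and each hour removes a fixed fraction of it. Up to 0.833 h, the gap reaches 3.7 percentage points while 16 points react, and the gap averages 2 points over that time. From there to 2.50 h, the gap loses 1.2 points while 11 points react, and it averages 3.2 points.

These two balances give the birth excess, the excess with which product is made, as 32.1%. They also give a healing rate of 0.913 /h, a half-life of 0.759 h. Both are readings and carry the scatter. That half-life is short against 5.0 h, so I take the healing as settled and expect the product excess to stay near 32.1%.

The forecast says 30.7% reacted, a product excess of 2.8% and a substrate excess of 1.2%, holding that the shrinking gap “points to a reversible reaction”. On the product excess we part.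

The flask gives 33.6% reacted, a product excess of 33.9% and a substrate excess of 1.70%.

    partner + catalyst + left-handed substrate → catalyst + left-handed product (k = 0.00190 /M²/s)
    partner + catalyst + right-handed substrate → catalyst + right-handed product (k = 8.80 × 10⁻⁴ /M²/s)
    left-handed substrate ⇌ right-handed substrate (k = 1.20 × 10⁻⁴ /s)
    2 partner → self-condensation product (k = 1.10 × 10⁻⁵ /M/s)
    catalyst ⇌ dormant form (K = 3.80, k = 2.10 × 10⁻⁴ /s)

The birth excess times the part reacted gives this flask a left-handed product lead of 11 points, and the flask holds 22.5% against 11.1%. The neighbouring flask has 0.40 M of partner, with its other charges held, and 10.5% reacts. The same split gives it 6.94% left-handed and 3.56% right-handed product. That neighbour holds 7.15% and 3.37%, a product excess of 36.0%.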